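The numbers were chosen freely; no experiment stands behind them.

Link formation and ring formation both run in proportion to the dissolved first end groups, so the ratio of their rates, the selectivity factor, is free of that concentration. They run level when second end groups stand at 76.1% of their charge, and I call this fraction the balance point.

solid first end groups 0.25 M; second end groups 0.237 M; time 1.5 h

    first end groups + second end groups → links (k1 = 0.0347 /M/s)
    first end groups + second end groups → rings, rate k2*[first end groups] as long as [second end groups] is above zero (k2 = 0.00626 /s)
    solid first end groups ⇌ first end groups, rate k3*(cs3 - [first end groups]) while solid is left; crystals form when [first end groups] > cs3 (cs3 = 0.21 M, k3 = 0.00598 /s)
    second end groups → decomposed reagent (k4 = 0.00184 /s)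

- solid, in amounts per volume of the solution: solid first end groups
- at the start none of the solid first end groups is in solution
- what has only dissolved of solid first end groups counts as not reacted
- the reaction counts as stopped when no species that holds the solid first end groups changes by six tenths of a point or more over the second half of the time
- run time (flask): 1.5 h

- the state of affairs at 1.5 h: stopped, and by what, or still going (for what has run out or reacted, a solid counts together with what of it has only dissolved) (the second end groups has run out first / it is still moving / all of the solid first end groups has reacted)
- the links standing at 1.5 h, as a percentage of the solid first end groups charged
- amount of links if the flask were left three thousand times as long, in percent of the solid first end groups charged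

In this flask I freeze the dissolved first end groups where dissolving matches their use at the charged second end groups, at 24.5% of the solid charge. Rings then take a steady stream, while links and decomposition, both first order in second end groups, split what remains, 53.6% of it to links. At that frozen level my reckoning brings second end groups to zero at 5.20 min, far sooner than the run time. Rings then hold 47.9% of the solid charge and links 25.1%. Together these stay below the charge, so I expect second end groups to run out first and the links to stay at that figure.

The forecast says: the second end groups has run out first, with links at 22.9% at the asked time and 22.9% in the long run, and it adds “Waiting longer adds nothing.” Its links stand lower than mine.

The simulation gives: the second end groups has run out first, with links at 23.0% and 23.0%, so the forecast holds.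

In this flask second end groups, the limiting reagent, stand at 0% by 0.150 h, and first end groups equal to 30.2% of the solid charge stay dissolved and unreacted. Links at 23.0% against rings at 46.8% correspond to a mean level of 37.4% of the second end groups' charge, below the balance point. A neighbouring flask, the same but with 0.59 M of second end groups, has its balance point at 30.6% of that charge. Taking the level of second end groups in that neighbouring flask as 0.295 M, the mean of charge and zero, I reckon that links get 62.1% of the first end groups that react. In that neighbouring flask first end groups end at 0%, rings at 37.8% and links at 62.2%.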